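**The easy step.** The easy step was the balance of G, the reagent charged in the smaller amount: G comes back at each turn, so its balance held it at its charge, and each route through G was pseudo-first-order. From that I had to choose the next run.

| setting | south | south-west | west |
|---|---|---|---|
| Z | 0.22 M | 0.22 M | 0.22 M |
| G | 0.22 mM | 0.22 mM | 0.22 mM |
| temperature | 25 °C | 0 °C | 50 °C |
| time | 3.0 min | 3.0 min | 3.0 min |

    G + L → G + Q (k1 = 27 /M/s, Ea1 = 38.0 kJ/mol)
    2 Z → Z2 (k2 = 0.18 /M/s, Ea2 = 36.0 kJ/mol)
    Z + G → G + J (k3 = 22 /M/s, Ea3 = 46.0 kJ/mol)
    E ⇌ J, rate k4*(cs4 - [J]) while solid is left; crystals form when [J] > cs4 (cs4 = 31 mM, k4 = 0.13 /s)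
    Z ⇌ L (K5 = 0.27, k5 = 0.033 /s, Ea5 = 69.0 kJ/mol, ΔH5 = 18.0 kJ/mol)
    (constants at 25 °C)

- in percentages every species weighs as the Z in it: one Z2 counts as two
- for J the E are counted in
- where a step has two of a species, its rate is k times that concentration squared, and two are used at each turn
- as a solid, counted per litre of solution: E
- the constants hold at 25 °C; other temperatures follow from the activation energies and enthalpies
- in a conversion L counts as not yet reacted

1. the best flask by amount of J, in percent of the Z charged; "all alike" if 1.5 percentage points covers them all (south / south-west / west / all alike)
2. amount of J at the end, in percent of the Z charged, south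
3. amount of J at the end, in percent of the Z charged, south-west
4. amount of J at the end, in percent of the Z charged, west

**One pool.** In south, Z and L exchange with a relaxation half-life of 0.0744 min, shorter than the run of 3.0 min, so I treated them as one pool P with L/Z at 0.27. P falls through G at b·P, with b = 0.304 /min, and by pairing of Z to Z2 at b·P·P/a. Here a is the crossover, the pool at which the G routes use material as fast as the pairing does: 22.7 mM. The charge of 0.22 M stood far above it, so pairing led at the start.

**South by hand.** Integrating this law left a pool of 13.0 mM at 3.0 min. J takes 75.1% of what goes through G, which gave 14.9% of J in south.

**The choice.** At a fixed charge, a larger crossover gives the G routes a larger part of the pool. The route to J has a higher activation energy than the pairing, so heat should raise the crossover. The equilibrium ratio L/Z rises with heat too (step enthalpy 18.0 kJ/mol) and sends more through L to Q, so my reckoning stopped at a lean, not a figure. I chose west and kept G and the time as written.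

**The forecast.** It named west, with 14.5% for south, 6.3% for south-west and 22.2% for west, holding that “heating shifts selectivity toward J”. My south figure stood slightly above its figure, and I made none for the other two flasks.

**The result.** The simulation gave west as best, with 14.6% for south, 6.16% for south-west and 22.5% for west.

**The turnover.** In south the pairing used Z 16 times as fast as the route to J at the start and 0.76 times as fast at the asked time. By then the south pool read 13.0 mM, below the crossover of 22.7 mM. For a neighbour flask, south with G at 0.130 mM, I reckoned a crossover of 13.4 mM, a final pool of 16.4 mM, and J at 9.41%. The simulated neighbour gave 9.27%.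

The numbers are those of an exercise; what happens was integrated by code.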